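Count the reach, not the rate.

| setting | amber | larch | cedar |
|---|---|---|---|
| substrate | 0.0067 M | 0.010 M | 0.010 M |
| coupling partner | 10 mM | 10.0 mM | 10.0 mM |
| free catalyst | 39 µM | 39 µM | 39 µM |
| added ligand | 82 µM | 82 µM | 250 µM |
| temperature | 5 °C | 5 °C | 5 °C |
| remark | run made earlier |  |  |
| time |  | 15 min | 8.0 min |

- amber (time / min: product / %): 0.833: 10.9; 2.50: 24.1; 4.00: 31.0; 6.00: 36.4; 10.0: 41.0

(standard deviation of a reading: 0.3 percentage points)

- the winner by amount of product, in percent of the substrate charged; "neither" if no more than 2 percentage points parts them (larch / cedar / neither)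
- how much product is there at the end, in percent of the substrate charged: larch
- how much product is there at the end, in percent of the substrate charged: cedar

- no earlier run changes the charge of added ligand; that part of a forecast is a guess

I write the rate as k[substrate][coupling partner], with substrate and coupling partner used one for one and k free to drift. The integrated second-order law then turns each reading into the time integral of k, which I call the reach. With unequal charges it is the logarithm of the rise of [coupling partner]/[substrate] from its start, over the difference of the charges; with equal charges it is the rise of the reciprocal of [substrate].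

Reading the amber rows downward, the reach is 0.0120 mM⁻¹, 0.0302 mM⁻¹, 0.0419 mM⁻¹, 0.0524 mM⁻¹ and 0.0626 mM⁻¹. The mean k of the first interval is 0.01440 mM⁻¹ min⁻¹, and that of the last is 0.002535 mM⁻¹ min⁻¹, which is less. So a single mean for the whole amber run, 0.006256 mM⁻¹ min⁻¹, will not do: it would put larch at 48.4 %.

Between the midpoints of those intervals k falls with a constant of 0.229 min⁻¹, which I read as the working catalyst fading. The tail after the last reading adds 0.007001 mM⁻¹, giving 0.0696 mM⁻¹. This is the total reach, an estimate from the amber readings of what amber's catalyst and ligand charges deliver at this temperature, and I assume that it carries over to the larger substrate charge.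

For larch the reach by 15 min is 0.0673 mM⁻¹, which gives 40.2 %. For cedar at amber's ligand charge the reach by 8.0 min is 0.0585 mM⁻¹, which gives 36.9 %. That is less than larch, a gap of 3.3 percentage points against the margin of 2 points, before the larger ligand charge, which no earlier run tests, has any say. I commit to larch.

The forecast also names larch, with 39 % for larch and 28 % for cedar, holding that “Added ligand most likely ties up catalyst and slows the reaction”.

    substrate + free catalyst ⇌ catalyst intermediate A (K = 130 L mol⁻¹, k = 3.40 × 10⁵ L mol⁻¹ min⁻¹, Ea = 14.0 kJ mol⁻¹, ΔH = −34.0 kJ mol⁻¹)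
    coupling partner + catalyst intermediate A ⇌ catalyst intermediate B (K = 94.0 L mol⁻¹, k = 1.00 × 10⁵ L mol⁻¹ min⁻¹, Ea = 38.0 kJ mol⁻¹, ΔH = −28.0 kJ mol⁻¹)
    catalyst intermediate B ⇌ free catalyst + product (K = 0.0220 M, k = 150 min⁻¹, Ea = 63.0 kJ mol⁻¹, ΔH = −25.0 kJ mol⁻¹)
    free catalyst → spent catalyst (k = 0.670 min⁻¹, Ea = 68.0 kJ mol⁻¹)
    free catalyst + added ligand ⇌ idle complex, settled at all times (K = 21000 L mol⁻¹, ΔH = 16.0 kJ mol⁻¹)
    (constants at 5 °C)

Larch gives 40.0 % and cedar 29.0 %, so larch holds more. At 8.00 min cedar has 33.2 % of the catalyst charged as idle complex and 50.6 % as spent catalyst; larch at 15.0 min has 3.54 % and 91.9 %. The reach of cedar by its end comes to 0.0409 mM⁻¹, less than the 0.0585 mM⁻¹ reckoned for amber's ligand charge. Left until 80.0 min, cedar stands at 41.4 %, a reach of 0.0707 mM⁻¹, against the total of 0.0696 mM⁻¹, which on this charge means 41.0 %.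

The runs come from a simulation on assumed constants, and the scatter is random.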